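## Retrosynthetic overview

1. Target ⇒ primary alcohol 17 + umbelliferone (Mitsunobu C–O bond). The exocyclic CH2 comes from a C2 ketone, and the C6 acetate from a C6 ketone.
2. The C4a methyl and C5 gem-dimethyl (three contiguous quaternary carbons, cis ring fusion) come from Li/NH3 opening of cyclopropyl ketone 11 with enolate methylation. Ketone 11 comes from OH-directed cyclopropanation of the allylic alcohol derived from enone 8.
3. Ring B is annulated onto ring-A ketone 5 with ethyl vinyl ketone; the Michael step, anti to the C1 side chain, sets C8a.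
4. Ring A is purchased as enone ketal 1. Its single stereocentre (future C1) and the CH2O carbon come from a new Cu-catalysed asymmetric conjugate hydroxymethylation with enolate methylation.
5. Ring order: A (commercial) → B (annulation) → transient cyclopropane → functional-group endgame.

**Assumptions**
- The SMILES is taken literally: a cis-fused decalin with a methyl on both ring-fusion carbons (16-carbon terpenoid part), with the C1 CH2OAr, C4a-Me, C8a-Me and C6-OAc all on one face; (1S,4aS,6S,8aR).
- The ligand enantiomer in Step 1 and the matched amine in Step 4 are assigned by analogy; the antipodal ligand (or benzylamine in Step 4) is used if the sense is opposite.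
- Decalin numbering for bicyclic compounds: C1 = CH bearing CH2O; C2 = ketal/ketone/methylene carbon; C4a and C8a = ring-fusion carbons; C5 = CMe2; C6 = O-bearing carbon.

## Route

**Step 1**
Reactants: 1 (1,4-dioxaspiro[4.5]dec-6-en-8-one); 2 ((chloromethyl)isopropoxydimethylsilane, used as its Grignard reagent)
Product: 3, (6R,7R)-6-{[isopropoxy(dimethyl)silyl]methyl}-7-methyl-1,4-dioxaspiro[4.5]decan-8-one (6,7-trans)
Conditions: 2, Mg, Et2O (Grignard formation); CuBr·SMe2 (5 mol %), (R,S)-Josiphos (6 mol %), t-BuOMe, –78 °C, slow addition; then MeI, DMPU, –78 → 0 °C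
Reagents that add atoms: Grignard of 2, CC(C)O[Si](C)(C)C[Mg]Cl; iodomethane, CI
Why: Proposed new method: the chiral Cu(I)–diphosphine complex takes up the β-hydrogen-free silylmethyl group from Mg, binds the Mg-activated enone as a π-complex, and oxidative addition/reductive elimination through a Cu(III) enolate sets C6 (future C1) enantioselectively; the resulting Mg enolate is then methylated regiospecifically at C7. The closest known reaction types are Cu/ferrocenyl-diphosphine asymmetric conjugate addition of simple alkyl Grignard reagents to cyclohexenones and the racemic CuI-catalysed conjugate addition of this Tamao hydroxymethyl-anion Grignard.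

**Step 2**
Reactants: 3
Product: 4, (6S,7R)-6-(hydroxymethyl)-7-methyl-1,4-dioxaspiro[4.5]decan-8-one
Conditions: 30% H2O2, KF, KHCO3, THF/MeOH, rt (crude 3 used directly)
Reagents that add atoms: hydrogen peroxide, OO
Why: Tamao–Kumada oxidation converts the alkoxysilyl C–Si bond to C–OH without touching the ketone or ketal; the C6 stereocentre is not involved.

**Step 3**
Reactants: 4
Product: 5, (6S,7R)-7-methyl-6-{[(triisopropylsilyl)oxy]methyl}-1,4-dioxaspiro[4.5]decan-8-one
Conditions: TIPSCl, imidazole, DMAP (cat.), CH2Cl2, rt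
Reagents that add atoms: TIPSCl, CC(C)[Si](Cl)(C(C)C)C(C)C
Why: Standard silylation of a primary alcohol; TIPS survives base, Zn carbenoids, Li/NH3, hydride and mild acid.

**Step 4**
Reactants: 5; 6 (ethyl vinyl ketone, pent-1-en-3-one)
Product: 7, (6S,7R)-7-methyl-7-(3-oxopentyl)-6-{[(triisopropylsilyl)oxy]methyl}-1,4-dioxaspiro[4.5]decan-8-one (7-Me cis to the C6 side chain)
Conditions: (R)-1-phenylethylamine, TsOH (cat.), toluene, Dean–Stark; then 6, THF, 40 °C; then 10% aq AcOH, rt
Reagents that add atoms: ethyl vinyl ketone (6), CCC(=O)C=C; water, O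
Why: d'Angelo-type Michael reaction of the more substituted secondary enamine occurs only at C7 and anti to the pseudo-axial C6 side chain (matched with the R amine), creating the C8a quaternary centre with its methyl cis to CH2OTIPS; the original C7 configuration is erased in the enamine.

**Step 5**
Reactants: 7
Product: 8, (1S,8aR)-5,8a-dimethyl-1-{[(triisopropylsilyl)oxy]methyl}-3,4,8,8a-tetrahydro-1H-spiro[naphthalene-2,2'-[1,3]dioxolan]-6(7H)-one
Conditions: NaOMe, MeOH, 60 °C
Reagents that add atoms: none
Why: Intramolecular aldol condensation (second stage of the Robinson annulation) closes ring B to the tetrasubstituted enone; no stereocentre is α to a carbonyl.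

**Step 6**
Reactants: 8
Product: 9, (1S,6S,8aR)-allylic alcohol, 5,8a-dimethyl-1-{[(triisopropylsilyl)oxy]methyl}-3,4,6,7,8,8a-hexahydro-1H-spiro[naphthalene-2,2'-[1,3]dioxolan]-6-ol (6-OH cis to 8a-Me)
Conditions: NaBH4, CeCl3·7H2O, MeOH, –40 °C
Reagents that add atoms: none
Why: Luche 1,2-reduction; hydride adds axially from the face opposite the angular methyl, as in Δ4-3-keto steroids giving 3β-ols, so the OH is cis to 8a-Me.

**Step 7**
Reactants: 9
Product: 10, (1S,4aR,5R,6S,8aR)-5,8a-dimethyl-4a,5-methano-1-{[(triisopropylsilyl)oxy]methyl}octahydro-1H-spiro[naphthalene-2,2'-[1,3]dioxolan]-6-ol (cyclopropane CH2, 6-OH and 8a-Me on the same face)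
Conditions: Et2Zn, CH2I2, CH2Cl2, 0 °C → rt
Reagents that add atoms: diiodomethane, ICI
Why: Hydroxyl-directed Simmons–Smith (Furukawa) cyclopropanation; the zinc alkoxide delivers CH2 syn to the 6-OH, placing the future C4a methyl carbon cis to 8a-Me.

**Step 8**
Reactants: 10
Product: 11, (1S,4aR,5R,8aR)-cyclopropyl ketone, 5,8a-dimethyl-4a,5-methano-1-{[(triisopropylsilyl)oxy]methyl}hexahydro-1H-spiro[naphthalene-2,2'-[1,3]dioxolan]-6(5H)-one
Conditions: Dess–Martin periodinane, NaHCO3, CH2Cl2, rt
Reagents that add atoms: none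
Why: Buffered Dess–Martin oxidation of the secondary carbinol; the ketal, silyl ether and cyclopropane are inert.

**Step 9**
Reactants: 11
Product: 12, (1S,4aS,8aR)-4a,5,5,8a-tetramethyl-1-{[(triisopropylsilyl)oxy]methyl}hexahydro-1H-spiro[naphthalene-2,2'-[1,3]dioxolan]-6(5H)-one (cis-fused, 4a-Me cis to 8a-Me)
Conditions: Li (2.3 equiv), t-BuOH (1 equiv), NH3/THF, –78 °C; isoprene; then MeI, –78 → –33 °C
Reagents that add atoms: iodomethane, CI
Why: Dissolving-metal reductive cleavage of the cyclopropyl ketone breaks the exocyclic C5–CH2 bond (best overlap with the C=O π system), giving the C4a methyl with the cyclopropane's configuration and a regiodefined C5 enolate; C-methylation (reductive alkylation) makes the gem-dimethyl.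

**Step 10**
Reactants: 12
Product: 13, (1S,4aS,6S,8aR)-4a,5,5,8a-tetramethyl-1-{[(triisopropylsilyl)oxy]methyl}octahydro-1H-spiro[naphthalene-2,2'-[1,3]dioxolan]-6-ol (6-OH cis to 4a-Me)
Conditions: L-Selectride, THF, –78 → 0 °C; NaOH, H2O2 work-up
Reagents that add atoms: none
Why: In the favoured cis-decalin conformer the 4a-methyl is axial and 1,3 to the carbonyl, so the bulky hydride attacks from the opposite (equatorial) side under steric-approach control, giving the alcohol cis to that methyl.

**Step 11**
Reactants: 13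
Product: 14, (1S,4aS,6S,8aR)-4a,5,5,8a-tetramethyl-1-{[(triisopropylsilyl)oxy]methyl}octahydro-1H-spiro[naphthalene-2,2'-[1,3]dioxolan]-6-yl acetate
Conditions: Ac2O, DMAP, Et3N, CH2Cl2, rt → 40 °C
Reagents that add atoms: acetic anhydride, CC(=O)OC(C)=O
Why: DMAP-catalysed acylation of the hindered secondary alcohol with retention at C6.

**Step 12**
Reactants: 14
Product: 15, (1S,4aS,6S,8aR)-6-acetoxy-4a,5,5,8a-tetramethyl-1-{[(triisopropylsilyl)oxy]methyl}octahydronaphthalen-2(1H)-one
Conditions: PPTS, acetone/H2O (9:1), 55 °C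
Reagents that add atoms: water, O
Why: Mild acid-catalysed transketalisation/hydrolysis frees the C2 ketone; the acetate and primary TIPS ether survive, and weak acid avoids C1 epimerisation and β-elimination.

**Step 13**
Reactants: 15
Product: 16, (1S,4aS,6S,8aR)-4a,5,5,8a-tetramethyl-2-methylene-1-{[(triisopropylsilyl)oxy]methyl}decahydronaphthalen-6-yl acetate
Conditions: Zn, CH2Br2, TiCl4, THF/CH2Cl2, 0 °C → rt
Reagents that add atoms: dibromomethane, BrCBr
Why: Takai–Lombardo methylenation is non-basic, so the epimerisable β-silyloxy C1 centre is preserved and the acetate is untouched.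

**Step 14**
Reactants: 16
Product: 17, (1S,4aS,6S,8aR)-1-(hydroxymethyl)-4a,5,5,8a-tetramethyl-2-methylenedecahydronaphthalen-6-yl acetate
Conditions: TBAF, AcOH, THF, rt
Reagents that add atoms: none
Why: Buffered fluoride desilylation leaves the acetate and the exocyclic alkene intact.

**Step 15**
Reactants: 17; 18 (umbelliferone, 7-hydroxy-2H-chromen-2-one)
Product: 19, 7-{[(1S,4aS,6S,8aR)-6-acetoxy-4a,5,5,8a-tetramethyl-2-methylenedecahydronaphthalen-1-yl]methoxy}-2H-chromen-2-one
Conditions: PPh3, DIAD, THF, 0 °C → rt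
Reagents that add atoms: umbelliferone (18), Oc1ccc2ccc(=O)oc2c1
Why: Mitsunobu etherification of the primary alcohol with an acidic phenol (pKa about 7.8) under neutral conditions; no stereocentre is involved.

## Compound list

1 | 1,4-dioxaspiro[4.5]dec-6-en-8-one | O=C1C=CC2(CC1)OCCO2 | starting material
2 | (chloromethyl)isopropoxydimethylsilane (used as its Grignard reagent) | ClC[Si](C)(C)OC(C)C | starting material
3 | (6R,7R)-6-{[isopropoxy(dimethyl)silyl]methyl}-7-methyl-1,4-dioxaspiro[4.5]decan-8-one | O1CCOC12CCC(=O)[C@H](C)[C@H]2C[Si](C)(C)OC(C)C | intermediate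
4 | (6S,7R)-6-(hydroxymethyl)-7-methyl-1,4-dioxaspiro[4.5]decan-8-one | O1CCOC12CCC(=O)[C@H](C)[C@H]2CO | intermediate
5 | (6S,7R)-7-methyl-6-{[(triisopropylsilyl)oxy]methyl}-1,4-dioxaspiro[4.5]decan-8-one | O1CCOC12CCC(=O)[C@H](C)[C@H]2CO[Si](C(C)C)(C(C)C)C(C)C | intermediate
6 | ethyl vinyl ketone (pent-1-en-3-one) | CCC(=O)C=C | starting material
7 | (6S,7R)-7-methyl-7-(3-oxopentyl)-6-{[(triisopropylsilyl)oxy]methyl}-1,4-dioxaspiro[4.5]decan-8-one | O1CCOC12CCC(=O)[C@@](CCC(=O)CC)(C)[C@H]2CO[Si](C(C)C)(C(C)C)C(C)C | intermediate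
8 | (1S,8aR)-5,8a-dimethyl-1-(TIPSO-methyl)-3,4,8,8a-tetrahydro-1H-spiro[naphthalene-2,2'-[1,3]dioxolan]-6(7H)-one | O1CCOC12CCC3=C(C)C(=O)CC[C@]3(C)[C@H]2CO[Si](C(C)C)(C(C)C)C(C)C | intermediate
9 | (1S,6S,8aR)-allylic alcohol of 8 (6-OH cis to 8a-Me) | O1CCOC12CCC3=C(C)[C@@H](O)CC[C@]3(C)[C@H]2CO[Si](C(C)C)(C(C)C)C(C)C | intermediate
10 | (1S,4aR,5R,6S,8aR)-4a,5-methano (cyclopropyl) carbinol; CH2, 6-OH and 8a-Me cis | O1CCOC12CC[C@]34C[C@@]3(C)[C@@H](O)CC[C@]4(C)[C@H]2CO[Si](C(C)C)(C(C)C)C(C)C | intermediate
11 | (1S,4aR,5R,8aR)-4a,5-methano 6-ketone | O1CCOC12CC[C@]34C[C@@]3(C)C(=O)CC[C@]4(C)[C@H]2CO[Si](C(C)C)(C(C)C)C(C)C | intermediate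
12 | (1S,4aS,8aR)-4a,5,5,8a-tetramethyl-1-(TIPSO-methyl)hexahydro-1H-spiro[naphthalene-2,2'-[1,3]dioxolan]-6(5H)-one, cis-fused | O1CCOC12CC[C@]3(C)C(C)(C)C(=O)CC[C@]3(C)[C@H]2CO[Si](C(C)C)(C(C)C)C(C)C | intermediate
13 | (1S,4aS,6S,8aR)-6-alcohol of 12 (OH cis to 4a-Me) | O1CCOC12CC[C@]3(C)C(C)(C)[C@@H](O)CC[C@]3(C)[C@H]2CO[Si](C(C)C)(C(C)C)C(C)C | intermediate
14 | (1S,4aS,6S,8aR)-6-acetate of 13 | O1CCOC12CC[C@]3(C)C(C)(C)[C@@H](OC(C)=O)CC[C@]3(C)[C@H]2CO[Si](C(C)C)(C(C)C)C(C)C | intermediate
15 | (1S,4aS,6S,8aR)-6-acetoxy-4a,5,5,8a-tetramethyl-1-(TIPSO-methyl)octahydronaphthalen-2(1H)-one | O=C1CC[C@]2(C)C(C)(C)[C@@H](OC(C)=O)CC[C@]2(C)[C@H]1CO[Si](C(C)C)(C(C)C)C(C)C | intermediate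
16 | (1S,4aS,6S,8aR)-4a,5,5,8a-tetramethyl-2-methylene-1-(TIPSO-methyl)decahydronaphthalen-6-yl acetate | C=C1CC[C@]2(C)C(C)(C)[C@@H](OC(C)=O)CC[C@]2(C)[C@H]1CO[Si](C(C)C)(C(C)C)C(C)C | intermediate
17 | (1S,4aS,6S,8aR)-1-(hydroxymethyl)-4a,5,5,8a-tetramethyl-2-methylenedecahydronaphthalen-6-yl acetate | C=C1CC[C@]2(C)C(C)(C)[C@@H](OC(C)=O)CC[C@]2(C)[C@H]1CO | intermediate
18 | umbelliferone (7-hydroxy-2H-chromen-2-one) | Oc1ccc2ccc(=O)oc2c1 | starting material
19 | 7-{[(1S,4aS,6S,8aR)-6-acetoxy-4a,5,5,8a-tetramethyl-2-methylenedecahydronaphthalen-1-yl]methoxy}-2H-chromen-2-one | C=C1CC[C@]2(C)C(C)(C)[C@@H](OC(C)=O)CC[C@]2(C)[C@H]1COc1ccc2ccc(=O)oc2c1 | target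

## Summary

Total steps: 15. Longest linear sequence: 15 (from 1).

Steps most likely to fail:

1. **Step 1 (proposed new asymmetric conjugate hydroxymethylation).** Transfer of the silylmethyl group from Cu may be slow or poorly enantioselective. Fallback with known chemistry: reverse the roles on the same enone. Use the established Cu/phosphoramidite conjugate addition of Me2Zn (the methyl goes on the future C8a), trap the zinc enolate as its TMS enol ether, and run a Lewis-acid Mukaiyama aldol with aqueous formaldehyde to place CH2OH trans on the future C1. Then protect as the TIPS ether, reduce and protect the old ketone (future C2, re-oxidised before Step 13), unmask the ketal as the C4a ketone, and rejoin at Step 4.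

2. **Step 9 (C-methylation of the congested enolate next to two quaternary carbons).** Fallback: after NH3 removal, trap the reductively generated enolate as the TMS enol ether, cyclopropanate it (Et2Zn/CH2I2, Conia-type), and open the siloxycyclopropane with base to the α-methyl ketone. This installs the second C5 methyl by carbenoid addition and ring opening instead of enolate alkylation.

3. **Step 7 (directed cyclopropanation of a tetrasubstituted alkene syn to the angular methyl).** Fallback: use methyl vinyl ketone in Step 4 to obtain the C5-unsubstituted enone. Install the C4a methyl by Cu-mediated conjugate addition (known to give the cis-dimethyl ring fusion) with MeI trapping of the enolate. Introduce the second C5 methyl after temporarily blocking C7 as its n-butylthiomethylene derivative, then deblock to reach 12.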